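Read two flasks at their hours, 25 h and 75 h, counting everything as a fraction of the E charged.

| flask | E | Q | G | remark | time | volume of the second phase over the first |
|---|---|---|---|---|---|---|
| amber | 0.050 M | 3 equiv | 3.5 mM | run made earlier |  |  |
| grey | 0.050 M | 3 equiv | 5.5 mM | run made earlier |  |  |
| Tuesday's | 0.050 M | 3.00 equiv | 2.50 mM |  | 25 h | 2.0 |
| Thursday's | 0.050 M | 3.00 equiv | 2.50 mM |  | 75 h | 2.0 |

- amber (time / h: J / %, E / %): 2.00: 0.7, 99.4; 5.00: 5.2, 94.5; 10.0: 12.3, 84.1; 25.0: 19.7, 52.7
- grey (time / h: J / %, E / %): 2.00: 1.3, 99.3; 5.00: 5.0, 95.5; 10.0: 11.2, 85.7; 25.0: 20.1, 55.4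

(readings scatter by 0.5 percentage points)

- in the second phase: Q; everything else is in the first
- charges count per volume of the first phase; a concentration in a rate is the amount of a species over the volume of its own phase; every rate counts per litre of the first phase
- steps thought possible: Z <-> Q; E + Z -> J; Z + J -> L; J -> X; Z + G -> D
- the earlier runs hold the two phases in the same ratio of volumes as the flask asked about

- which of the two there is more of at the end, Tuesday's (X / J)
- which of the two there is more of at the end, Thursday's (X / J)
- J at the end, in percent of the E charged, Tuesday's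
- J at the end, in percent of the E charged, Thursday's

Start from amber at 25.0 h. Subtract E and J from the charge and 27.6% has gone past J, into X or L, but the readings don't split it. J over that remainder gives 71.4%: call this the crossing share, the part of the remainder (the selectivity for X) that X must hold to match J.

Carry it to Tuesday's, which has less G. Grey, with 5.5 mM of G against amber's 3.5 mM, ends 2.7 percentage points higher in E and 0.4 points higher in J, so take amber's figures. With Z + J → L open beside J → X, a share of 71.4% is a lot to ask of X, so bet on J for Tuesday's. By Thursday's, expect J to have fallen and the remainder to have grown, so the crossing share shrinks: bet on X.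

The forecast says X for Tuesday's and X for Thursday's, with J at 20.3% (19% to 21.8%) and 5.5% (3.5% to 8.5%), on the ground that “about 28% of the E charged has gone on past J, so X leads”.

Tuesday's gives J 20.5% and X 15.2%, so J leads. Thursday's gives J 5.72% and X 45.6%, so X leads.

    Z ⇌ Q, rate k1*([Z] - [Q]/K1) per volume of the first phase (partition coefficient = 1.10, kL = 1.30 × 10⁻⁵ s⁻¹)
    E + Z → J (k = 5.40 × 10⁻⁴ M⁻¹ s⁻¹)
    Z + J → L (k = 6.60 × 10⁻⁴ M⁻¹ s⁻¹)
    J → X (k = 1.30 × 10⁻⁵ s⁻¹)
    Z + G → D (k = 0.00430 M⁻¹ s⁻¹)

In Tuesday's flask L holds 11.9% beside X, so X has 56.0% of the remainder, less than the crossing share of 71.4% read from amber. The difference in time is the main reason for Thursday's lower J: J there stands at 5.72%, against 20.5% with that difference taken away. So Thursday's crossing share drops to 6.68%, less than X's part of the remainder in that flask, 53.3%.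

The readings stem from a simulated flask on assumed constants.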